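**Retrosynthetic overview**
- Last bond made: the ring A aryl–acetyl C–C bond, formed on the fully assembled, protected depside from its aryl bromide and tributyl(1-ethoxyethenyl)stannane (a masked acetyl anion). One acidic work-up then unmasks the ketone and all three phenols.
- Before that: the depside ester C–O bond, from a ring A phenol flanked by two MOM ethers and the ring B acid chloride.
- Ring A piece: olivetol → bis-MOM ether → lithiation between the two ethers, borylation and oxidation (central OH) → bromination at the only kind of free ring position.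
- Ring B piece: methyl 2,4-dihydroxy-6-propylbenzoate → 4-O-MOM and 2-O-methyl in one pot → saponification.
- No ring is formed: both benzene rings are bought (ring A as olivetol, ring B as the divarinate ester).

Assumption: the target has no stereocentre or other stereogenic element, so "single enantiomer" is read as the one achiral compound drawn.

**Route**

Step 1
Reactants: 1 olivetol (5-pentylbenzene-1,3-diol)
Product: 2 1,3-bis(methoxymethoxy)-5-pentylbenzene
Conditions: MOMCl, i-Pr2NEt, CH2Cl2, 0 °C → rt
Reagents that add atoms: chloromethyl methyl ether (MOMCl), COCCl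
Why: Williamson-type O-alkylation of both phenols gives acid-labile MOM ethers that also serve as the directing groups for the next lithiation.

Step 2
Reactants: 2 1,3-bis(methoxymethoxy)-5-pentylbenzene
Product: 5 2,6-bis(methoxymethoxy)-4-pentylphenol, via aryllithium 3 (not isolated), via lithium aryltrimethoxyborate 4 (not isolated)
Conditions: n-BuLi, THF, 0 °C → rt; B(OMe)3, −78 °C → rt; 30% aq H2O2, 0 °C → rt
Reagents that add atoms: hydrogen peroxide, OO
Why: Directed ortho-metalation places lithium on the carbon between the two MOM ethers, and borylation followed by boronate oxidation (1,2-aryl shift from boron to oxygen) turns that C–Li into the only free OH of the ring.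

Step 3
Reactants: 5 2,6-bis(methoxymethoxy)-4-pentylphenol
Product: 6 3-bromo-2,6-bis(methoxymethoxy)-4-pentylphenol
Conditions: NBS (1.0 equiv), MeCN, −20 → 0 °C
Reagents that add atoms: N-bromosuccinimide (NBS), O=C1CCC(=O)N1Br
Why: Electrophilic aromatic bromination, in which the two equivalent free positions are each ortho to one MOM ether and para to the other, so one equivalent of NBS gives a single monobromide.

Step 4
Reactants: 7 methyl 2,4-dihydroxy-6-propylbenzoate
Product: 9 methyl 2-methoxy-4-(methoxymethoxy)-6-propylbenzoate, via 4-O-MOM ether 8 (not isolated)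
Conditions: K2CO3, MOMCl (1.05 equiv), DMF, 0 °C → rt; then MeI (3 equiv), 45 °C
Reagents that add atoms: chloromethyl methyl ether (MOMCl), COCCl; iodomethane (MeI), CI
Why: Chemoselective Williamson etherification, in which the 2-OH is hydrogen-bonded to the ester carbonyl so MOMCl takes the 4-OH first, and only excess MeI with warming alkylates the chelated 2-OH.

Step 5
Reactants: 9 methyl 2-methoxy-4-(methoxymethoxy)-6-propylbenzoate
Product: 10 2-methoxy-4-(methoxymethoxy)-6-propylbenzoic acid
Conditions: KOH, DMSO/H2O (4:1), 90 °C; then 1 M HCl to pH 4, 0 °C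
Reagents that add atoms: potassium hydroxide, [K+].[OH-]
Why: Saponification of the hindered methyl ester with hot KOH in aqueous DMSO, to which the MOM and methyl aryl ethers are inert, followed by a cold, brief acidification that spares the MOM group.

Step 6
Reactants: 10 2-methoxy-4-(methoxymethoxy)-6-propylbenzoic acid; 6 3-bromo-2,6-bis(methoxymethoxy)-4-pentylphenol
Product: 12 3-bromo-2,6-bis(methoxymethoxy)-4-pentylphenyl 2-methoxy-4-(methoxymethoxy)-6-propylbenzoate, via acid chloride 11 (not isolated)
Conditions: 1-chloro-N,N,2-trimethylprop-1-en-1-amine, CH2Cl2, 0 °C → rt; then 6, Et3N, DMAP (cat.), CH2Cl2, 0 → 40 °C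
Reagents that add atoms: none
Why: Nucleophilic acyl substitution of an acid chloride by a phenol under DMAP catalysis, with the acid chloride made under neutral conditions so the MOM groups survive, and with the central OH as the only free hydroxyl so the ester can form only there.

Step 7
Reactants: 12 3-bromo-2,6-bis(methoxymethoxy)-4-pentylphenyl 2-methoxy-4-(methoxymethoxy)-6-propylbenzoate
Product: 14 3-acetyl-2,6-dihydroxy-4-pentylphenyl 4-hydroxy-2-methoxy-6-propylbenzoate, via enol ether 13 (not isolated)
Conditions: tributyl(1-ethoxyethenyl)stannane, Pd(P(t-Bu)3)2 (5 mol %), CsF, 1,4-dioxane, 100 °C; then 3 M aq HCl, THF, 45 °C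
Reagents that add atoms: tributyl(1-ethoxyethenyl)stannane, CCCC[Sn](CCCC)(CCCC)C(=C)OCC; water, O
Why: Migita–Kosugi–Stille coupling in which the α-stannyl enol ether acts as an acetyl anion equivalent toward the aryl bromide (joining an aryl halide carbon and an acyl carbon, both electrophilic by nature) with a bulky, fluoride-assisted palladium catalyst suited to the di-ortho-substituted bromide, after which aqueous HCl hydrolyses the enol ether to the methyl ketone and cleaves the three MOM ethers while the hindered aryl ester stays intact.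

**Compound list**

1 | olivetol (5-pentylbenzene-1,3-diol) | CCCCCc1cc(O)cc(O)c1 | starting material
2 | 1,3-bis(methoxymethoxy)-5-pentylbenzene | CCCCCc1cc(OCOC)cc(OCOC)c1 | intermediate
3 | [2,6-bis(methoxymethoxy)-4-pentylphenyl]lithium | CCCCCc1cc(OCOC)c([Li])c(OCOC)c1 | intermediate
4 | lithium [2,6-bis(methoxymethoxy)-4-pentylphenyl]trimethoxyborate | [Li+].CCCCCc1cc(OCOC)c([B-](OC)(OC)OC)c(OCOC)c1 | intermediate
5 | 2,6-bis(methoxymethoxy)-4-pentylphenol | CCCCCc1cc(OCOC)c(O)c(OCOC)c1 | intermediate
6 | 3-bromo-2,6-bis(methoxymethoxy)-4-pentylphenol | CCCCCc1cc(OCOC)c(O)c(OCOC)c1Br | intermediate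
7 | methyl 2,4-dihydroxy-6-propylbenzoate | CCCc1cc(O)cc(O)c1C(=O)OC | starting material
8 | methyl 2-hydroxy-4-(methoxymethoxy)-6-propylbenzoate | CCCc1cc(OCOC)cc(O)c1C(=O)OC | intermediate
9 | methyl 2-methoxy-4-(methoxymethoxy)-6-propylbenzoate | CCCc1cc(OCOC)cc(OC)c1C(=O)OC | intermediate
10 | 2-methoxy-4-(methoxymethoxy)-6-propylbenzoic acid | CCCc1cc(OCOC)cc(OC)c1C(=O)O | intermediate
11 | 2-methoxy-4-(methoxymethoxy)-6-propylbenzoyl chloride | CCCc1cc(OCOC)cc(OC)c1C(Cl)=O | intermediate
12 | 3-bromo-2,6-bis(methoxymethoxy)-4-pentylphenyl 2-methoxy-4-(methoxymethoxy)-6-propylbenzoate | CCCCCc1cc(OCOC)c(OC(=O)c2c(CCC)cc(OCOC)cc2OC)c(OCOC)c1Br | intermediate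
13 | 3-(1-ethoxyethenyl)-2,6-bis(methoxymethoxy)-4-pentylphenyl 2-methoxy-4-(methoxymethoxy)-6-propylbenzoate | CCCCCc1cc(OCOC)c(OC(=O)c2c(CCC)cc(OCOC)cc2OC)c(OCOC)c1C(=C)OCC | intermediate
14 | 3-acetyl-2,6-dihydroxy-4-pentylphenyl 4-hydroxy-2-methoxy-6-propylbenzoate | CCCCCc1cc(O)c(OC(=O)c2c(CCC)cc(O)cc2OC)c(O)c1C(C)=O | target

**Step count and risks**

Total step count: 7. Longest linear sequence: 5 (steps 1, 2, 3, 6, 7).

Steps most likely to fail:

Step 7. The bromide sits between a MOM ether and the pentyl chain on an electron-rich ring, so oxidative addition may be slow and protodebromination may compete. The aryl ester must also survive fluoride at 100 °C, and the acid step must remove three MOM groups without acyl migration or capture of the released formaldehyde by the phenols. The fallback sets out from 6 and comes back at 14. It moves the acetyl-anion coupling ahead of the esterification, so the ester never meets palladium, fluoride or heat, and each unmasking gets its own conditions. Bromophenol 6 is coupled with tributyl(1-ethoxyethenyl)stannane (Pd(P(t-Bu)3)2, CsF, dioxane, 100 °C) to give 3-(1-ethoxyethenyl)-2,6-bis(methoxymethoxy)-4-pentylphenol F1. Oxalic acid on wet silica gel (CH2Cl2, rt) hydrolyses only the enol ether to 1-[3-hydroxy-2,4-bis(methoxymethoxy)-6-pentylphenyl]ethanone F2. F2 is acylated with acid chloride 11 (made from 10 as in step 6; Et3N, DMAP, CH2Cl2) to 3-acetyl-2,6-bis(methoxymethoxy)-4-pentylphenyl 2-methoxy-4-(methoxymethoxy)-6-propylbenzoate F3. 3 M aq HCl in THF at 45 °C then removes the three MOM groups to give 14.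

Step 3. Phenol 5 is very electron-rich and oxidation-prone, so NBS may over-brominate or oxidise it to quinoid products instead of giving the clean monobromide. The fallback sets out from 2 and comes back at 6, and puts the halogen in before the oxygen. NBS in MeCN at 0 °C brominates 2 para to one MOM ether to give 2-bromo-1,5-bis(methoxymethoxy)-3-pentylbenzene F4. The C–H between the two MOM ethers is then removed with lithium 2,2,6,6-tetramethylpiperidide in the presence of B(Oi-Pr)3 (in-situ quench, THF, −78 °C; an amide base does not undergo bromine–lithium exchange), giving lithium [3-bromo-2,6-bis(methoxymethoxy)-4-pentylphenyl]tri(propan-2-yloxy)borate F5. Oxidation of F5 with H2O2 gives 6.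

Step 5. Hydroxide addition to the di-ortho-substituted ester carbonyl is slow, and forcing base or a careless acidification costs material. The fallback sets out from 9 and comes back at 10, and replaces the hydrolysis by a redox detour. LiAlH4 (THF, 0 °C → rt) reduces 9 to [2-methoxy-4-(methoxymethoxy)-6-propylphenyl]methanol F6. MnO2 (CH2Cl2, rt) oxidises F6 to 2-methoxy-4-(methoxymethoxy)-6-propylbenzaldehyde F7. Pinnick oxidation (NaClO2, NaH2PO4, 2-methylbut-2-ene, t-BuOH/H2O) then gives 10.

**Further compounds**

F1 | step 7 | 3-(1-ethoxyethenyl)-2,6-bis(methoxymethoxy)-4-pentylphenol | CCCCCc1cc(OCOC)c(O)c(OCOC)c1C(=C)OCC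
F2 | step 7 | 1-[3-hydroxy-2,4-bis(methoxymethoxy)-6-pentylphenyl]ethanone | CCCCCc1cc(OCOC)c(O)c(OCOC)c1C(C)=O
F3 | step 7 | 3-acetyl-2,6-bis(methoxymethoxy)-4-pentylphenyl 2-methoxy-4-(methoxymethoxy)-6-propylbenzoate | CCCCCc1cc(OCOC)c(OC(=O)c2c(CCC)cc(OCOC)cc2OC)c(OCOC)c1C(C)=O
F4 | step 3 | 2-bromo-1,5-bis(methoxymethoxy)-3-pentylbenzene | CCCCCc1cc(OCOC)cc(OCOC)c1Br
F5 | step 3 | lithium [3-bromo-2,6-bis(methoxymethoxy)-4-pentylphenyl]tri(propan-2-yloxy)borate | [Li+].CCCCCc1cc(OCOC)c([B-](OC(C)C)(OC(C)C)OC(C)C)c(OCOC)c1Br
F6 | step 5 | [2-methoxy-4-(methoxymethoxy)-6-propylphenyl]methanol | CCCc1cc(OCOC)cc(OC)c1CO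
F7 | step 5 | 2-methoxy-4-(methoxymethoxy)-6-propylbenzaldehyde | CCCc1cc(OCOC)cc(OC)c1C=O
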